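The numbers come from no measurement; the run is a simulation.

Start from what is slow: in this flask, reagent can leave no faster than the small charge of second catalyst turns it over.

substrate 0.052 M; reagent 0.0494 M; capture agent 5.20 mM; free catalyst 7.3 mM; second catalyst 0.10 mM; time 20 min

    substrate + free catalyst ⇌ free catalyst + open intermediate (K1 = 7.6, k1 = 22 L mol⁻¹ s⁻¹)
    open intermediate + capture agent → trapped intermediate (k2 = 1.5 L mol⁻¹ s⁻¹)
    second catalyst + open intermediate ⇌ catalyst intermediate (K3 = 9700 L mol⁻¹, k3 = 1100 L mol⁻¹ s⁻¹)
    substrate → decomposition product (k4 = 7.6 × 10⁻⁵ s⁻¹)
    reagent + catalyst intermediate → second catalyst + target (k5 = 140 L mol⁻¹ s⁻¹)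

- how much target there is at 20 min, in percent of the substrate charged
- how much trapped intermediate there is at 20 min, in percent of the substrate charged

1. First guess. Reagent and capture agent together exceed the substrate, so substrate is the limiting reagent. If capture agent is used up, trapped intermediate is 10.0 % of the substrate and L = 2.60 mM of reagent stays over. But target formation competes for the same open intermediate, so capture agent may survive.

2. Clocks. With second catalyst held as catalyst intermediate, reagent decays with time constant τ = 71.4 s. Capture agent, facing a pool of substrate plus open intermediate as large as the substrate charge, has 12.8 s, which is shorter. But only part of the substrate is open, and only part of the second catalyst is bound. At the charges, these shares are 88.4 % and 88.0 %. They are about equal, so at the start they slow both clocks alike; I drop them, and assume for the rest of the run what is reckoned here for the start.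

3. The pool shrinks, though, so the start rate overstates capture. Decomposition aside, the pool is the reagent concentration R minus L plus the capture agent still unspent; I drop that last term, at most 10.0 % of the substrate charge, and take the pool as R − L, with B the reagent charge and k the capture rate constant 1.5 L mol⁻¹ s⁻¹. Integrating k·τ·(R − L)/R over R from L to B gives X = k·τ·[(B − L) − L·ln(B/L)] = 4.19. This is the capture exposure, the e-foldings capture agent suffers before the pool empties.

4. My reckoning. I expect 1.51 % of the capture agent to survive, so I reckon trapped intermediate at 9.85 % and target at 90.2 % of the substrate charged. Decomposition is ignored, since the half-life of substrate by that step alone, 150 min, far exceeds τ. The run also outlasts τ.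

5. The forecast says 90 % target and 9.9 % trapped intermediate: “Integrating over the run gives an exponent of about 4.5”, where my X is 4.19.

The simulation of this flask gives 90.0 % target and 9.85 % trapped intermediate, with 1.50 % of the capture agent left against the reckoned 1.51 %. Now raise capture agent to 0.013 M in the neighbouring flask. There L = 10.4 mM, and exposure falls to 2.44, so 8.70 % should survive and trapped intermediate should reach 22.8 %. That neighbouring flask holds 5.92 % of its capture agent at 20.0 min, with trapped intermediate at 23.5 % and target at 76.4 %.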